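**Plan**
1. Retrosynthesis: the three O–CH3 bonds are cut first, since all phenols travel as methyl ethers. Next the C7–O and C8–C(=O) bonds are cut together, then C4–phenyl, then the pyranone ring (C3=C4 and O1–C2).
2. Enabling feature: on ring A the C7 hydroxyl and the C8 ketone sit on adjacent carbons (an ortho-hydroxyaryl ketone), and C8 is flanked by the lactone oxygen O1 on C8a. A C7–C8 aryne and a cinnamic acid supply both bonds at once, and O1 polarises the aryne in the sense required.
3. Forward: ring A is dressed first. Silicon goes onto the future C7 by organolithium chemistry before any lactone exists. Two ortho-formylations and one Baeyer–Villiger oxidation then bring in O1 and C4.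
4. The pyranone ring closes by Wittig olefination and lactonisation, and phenyl is added to C4. The C8 oxygen is then unmasked and triflated, and the side chain is joined in the aryne step, which closes no ring.
5. Stereochemistry: the only stereocentre, C4 (R), comes from a rhodium/(R)-Segphos 1,4-addition of phenylboronic acid to the coumarin. The E alkene is bought with the acid.

Key step: step 10

Remark: chroman-2-one numbering (O1, C2 to C8a) is used throughout. The facial sense of (R)-Segphos is assumed to be the one known for simple coumarins, which gives the R lactone; the CIP order at C4 (C4a > phenyl > C3 > H) is the same in every compound of the route.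

Step 1
Reactants: 1 2-bromo-4-methoxyphenol
Product: 3 4-methoxy-2-(trimethylsilyl)phenol, via silyl ether 2 (not isolated)
Conditions: HMDS, THF, reflux; evaporate; n-BuLi, THF, −78 °C to rt; aq NH4Cl
Reagents that add atoms: hexamethyldisilazane, C[Si](C)(C)N[Si](C)(C)C
Why: O-silylation followed by bromine–lithium exchange triggers a retro-Brook (1,3 O-to-C) silyl shift, driven by the greater stability of the lithium phenoxide over the aryllithium, which is the standard entry to ortho-silylphenols.

Step 2
Reactants: 3 4-methoxy-2-(trimethylsilyl)phenol
Product: 4 2-hydroxy-5-methoxy-3-(trimethylsilyl)benzaldehyde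
Conditions: MgCl2, Et3N, (CH2O)n, MeCN, reflux; 1 M HCl
Reagents that add atoms: paraformaldehyde (as formaldehyde), C=O
Why: In the Casnati–Skattebøl ortho-formylation the magnesium phenoxide delivers formaldehyde only ortho to oxygen, and the single free ortho carbon (the future C8a) is the only site open, as with other phenols that carry a bulky ortho group.

Step 3
Reactants: 4 2-hydroxy-5-methoxy-3-(trimethylsilyl)benzaldehyde
Product: 5 2-(benzyloxy)-5-methoxy-3-(trimethylsilyl)benzaldehyde
Conditions: BnBr, K2CO3, DMF, rt to 50 °C
Reagents that add atoms: benzyl bromide, BrCc1ccccc1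
Why: This Williamson etherification masks the future C8 oxygen with a group that withstands peracid, mild base, heat and the rhodium step and later leaves by neutral hydrogenolysis without touching the C–Si bond.

Step 4
Reactants: 5 2-(benzyloxy)-5-methoxy-3-(trimethylsilyl)benzaldehyde
Product: 7 2-(benzyloxy)-5-methoxy-3-(trimethylsilyl)phenol, via aryl formate 6 (not isolated)
Conditions: mCPBA, CH2Cl2, 0 °C to rt; then K2CO3 (cat.), MeOH, rt
Reagents that add atoms: mCPBA, O=C(OO)c1cccc(Cl)c1
Why: In this Baeyer–Villiger (Dakin-type) oxidation the electron-rich aryl group with its ortho alkoxy substituent migrates in preference to hydride, and gentle methanolysis of the formate frees the phenol oxygen that becomes O1.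

Step 5
Reactants: 7 2-(benzyloxy)-5-methoxy-3-(trimethylsilyl)phenol
Product: 8 3-(benzyloxy)-2-hydroxy-6-methoxy-4-(trimethylsilyl)benzaldehyde
Conditions: MgCl2, Et3N, (CH2O)n, MeCN, reflux; 1 M HCl
Reagents that add atoms: paraformaldehyde (as formaldehyde), C=O
Why: In this second Casnati–Skattebøl formylation one ortho carbon already carries OBn, so magnesium-directed delivery can reach only the carbon between OH and OMe (the future C4a), as in the formylation of 3,5-dimethoxyphenol.

Step 6
Reactants: 8 3-(benzyloxy)-2-hydroxy-6-methoxy-4-(trimethylsilyl)benzaldehyde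
Product: 10 8-(benzyloxy)-5-methoxy-7-(trimethylsilyl)-2H-chromen-2-one, via acrylate 9 (not isolated)
Conditions: Ph3P=CHCO2Et, PhNEt2, reflux
Reagents that add atoms: ethyl (triphenylphosphoranylidene)acetate, CCOC(=O)C=P(c1ccccc1)(c1ccccc1)c1ccccc1
Why: Wittig olefination with the stabilised ylide, thermal E/Z equilibration and lactonisation in the hot amine solvent make up the usual one-flask conversion of salicylaldehydes into 3,4-unsubstituted coumarins.

Step 7
Reactants: 10 8-(benzyloxy)-5-methoxy-7-(trimethylsilyl)-2H-chromen-2-one; 11 phenylboronic acid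
Product: 12 (R)-8-(benzyloxy)-5-methoxy-4-phenyl-7-(trimethylsilyl)chroman-2-one
Conditions: Rh(acac)(C2H4)2 (3 mol %), (R)-Segphos, 11 (excess), dioxane/H2O 10:1, 60 °C
Reagents that add atoms: none
Why: In the Hayashi–Miyaura asymmetric 1,4-addition the phenylrhodium species bound to (R)-Segphos inserts the C3=C4 bond from one face and the rhodium enolate is hydrolysed, a reaction known to turn coumarins into (R)-4-arylchroman-2-ones with this ligand enantiomer, so C4 is set as R by the catalyst.

Step 8
Reactants: 12 (R)-8-(benzyloxy)-5-methoxy-4-phenyl-7-(trimethylsilyl)chroman-2-one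
Product: 13 (R)-8-hydroxy-5-methoxy-4-phenyl-7-(trimethylsilyl)chroman-2-one
Conditions: H2 (1 atm), Pd/C, EtOAc, rt
Reagents that add atoms: none
Why: Hydrogenolysis of the benzyl aryl ether is neutral, so the lactone, the aryl–silicon bond and the C4 centre should all be left alone.

Step 9
Reactants: 13 (R)-8-hydroxy-5-methoxy-4-phenyl-7-(trimethylsilyl)chroman-2-one
Product: 14 (R)-5-methoxy-2-oxo-4-phenyl-7-(trimethylsilyl)chroman-8-yl trifluoromethanesulfonate
Conditions: Tf2O, pyridine, CH2Cl2, 0 °C
Reagents that add atoms: trifluoromethanesulfonic anhydride, O=S(=O)(OS(=O)(=O)C(F)(F)F)C(F)(F)F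
Why: O-sulfonylation of an ortho-silylphenol is the standard last step towards ortho-silylaryl triflates, and pyridine at 0 °C is too mild to open the lactone.

Step 10
Reactants: 14 (R)-5-methoxy-2-oxo-4-phenyl-7-(trimethylsilyl)chroman-8-yl trifluoromethanesulfonate; 15 (E)-3,4-dimethoxycinnamic acid
Product: 17 (R)-8-[(E)-3-(3,4-dimethoxyphenyl)acryloyl]-7-hydroxy-5-methoxy-4-phenylchroman-2-one, via aryne 16 (not isolated)
Conditions: CsF (5 equiv), 15 (2 equiv), THF (0.03 M), sealed tube, 125 °C; cold 1 M HCl
Reagents that add atoms: none
Why: Desilylation at C7 by fluoride with loss of triflate from C8 unveils aryne 16; the carboxylate of 15 adds through oxygen at C7, the C8 carbanion closes onto the neighbouring ester carbonyl to a four-membered alkoxide, and this collapses to the C8 ketone and the C7 phenoxide, a formal insertion into the acyl C–O bond. The closest known reaction is the addition of carboxylic acids, α,β-unsaturated ones included, to arynes from ortho-silylaryl triflates, which in hot dilute THF gives ortho-hydroxyaryl ketones rather than aryl esters. No ring is closed and no stereocentre is made, and C4, which is β to the lactone carbonyl and not acidified, should keep its configuration. The step needs attack at C7: the electronegative O1 on C8a distorts the aryne so that C7 is the more linear and more electrophilic carbon and charge builds at C8 next to O1, C7 has only C6–H beside it, and the weak opposing inductive pull of the remote C5 methoxy group should not overturn this bias. C2 of the lactone is locked anti to C8 across O1 and lies out of reach of the carbanion, so only the freely rotating new ester can hand over its acyl group. Oxa-Michael closure of the C7 phenoxide onto the enone is reversible through E1cB opening, so a cold acidic quench of the basic mixture should release the open E-enone.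

Step 11
Reactants: 17 (R)-8-[(E)-3-(3,4-dimethoxyphenyl)acryloyl]-7-hydroxy-5-methoxy-4-phenylchroman-2-one
Product: 18 (R)-8-[(E)-3-(3,4-dihydroxyphenyl)acryloyl]-5,7-dihydroxy-4-phenylchroman-2-one
Conditions: BBr3 (excess), CH2Cl2, −78 °C to rt; ice water
Reagents that add atoms: none
Why: In this Lewis-acid ether cleavage BBr3 binds each aryl methyl ether oxygen and bromide removes the methyl group by SN2, a standard way from methoxychalcones to hydroxychalcones, while boron chelation between the C7 oxygen and the ketone should hold that phenol away from the enone and C4 is not involved.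

**Compound list**
1 | 2-bromo-4-methoxyphenol | COc1ccc(O)c(Br)c1 | starting material
2 | (2-bromo-4-methoxyphenoxy)trimethylsilane | COc1ccc(O[Si](C)(C)C)c(Br)c1 | intermediate
3 | 4-methoxy-2-(trimethylsilyl)phenol | COc1ccc(O)c([Si](C)(C)C)c1 | intermediate
4 | 2-hydroxy-5-methoxy-3-(trimethylsilyl)benzaldehyde | COc1cc(C=O)c(O)c([Si](C)(C)C)c1 | intermediate
5 | 2-(benzyloxy)-5-methoxy-3-(trimethylsilyl)benzaldehyde | COc1cc(C=O)c(OCc2ccccc2)c([Si](C)(C)C)c1 | intermediate
6 | 2-(benzyloxy)-5-methoxy-3-(trimethylsilyl)phenyl formate | COc1cc(OC=O)c(OCc2ccccc2)c([Si](C)(C)C)c1 | intermediate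
7 | 2-(benzyloxy)-5-methoxy-3-(trimethylsilyl)phenol | COc1cc(O)c(OCc2ccccc2)c([Si](C)(C)C)c1 | intermediate
8 | 3-(benzyloxy)-2-hydroxy-6-methoxy-4-(trimethylsilyl)benzaldehyde | COc1cc([Si](C)(C)C)c(OCc2ccccc2)c(O)c1C=O | intermediate
9 | ethyl (E)-3-[3-(benzyloxy)-2-hydroxy-6-methoxy-4-(trimethylsilyl)phenyl]acrylate | CCOC(=O)/C=C/c1c(OC)cc([Si](C)(C)C)c(OCc2ccccc2)c1O | intermediate
10 | 8-(benzyloxy)-5-methoxy-7-(trimethylsilyl)-2H-chromen-2-one | O=c1ccc2c(OC)cc([Si](C)(C)C)c(OCc3ccccc3)c2o1 | intermediate
11 | phenylboronic acid | OB(O)c1ccccc1 | starting material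
12 | (R)-8-(benzyloxy)-5-methoxy-4-phenyl-7-(trimethylsilyl)chroman-2-one | O=C1C[C@H](c2ccccc2)c2c(OC)cc([Si](C)(C)C)c(OCc3ccccc3)c2O1 | intermediate
13 | (R)-8-hydroxy-5-methoxy-4-phenyl-7-(trimethylsilyl)chroman-2-one | O=C1C[C@H](c2ccccc2)c2c(OC)cc([Si](C)(C)C)c(O)c2O1 | intermediate
14 | (R)-5-methoxy-2-oxo-4-phenyl-7-(trimethylsilyl)chroman-8-yl trifluoromethanesulfonate | O=C1C[C@H](c2ccccc2)c2c(OC)cc([Si](C)(C)C)c(OS(=O)(=O)C(F)(F)F)c2O1 | intermediate
15 | (E)-3,4-dimethoxycinnamic acid | COc1ccc(/C=C/C(=O)O)cc1OC | starting material
16 | (R)-7,8-didehydro-5-methoxy-4-phenylchroman-2-one (C7–C8 aryne) | O=C1C[C@H](c2ccccc2)C2=C(O1)C#CC=C2OC | intermediate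
17 | (R)-8-[(E)-3-(3,4-dimethoxyphenyl)acryloyl]-7-hydroxy-5-methoxy-4-phenylchroman-2-one | O=C1C[C@H](c2ccccc2)c2c(OC)cc(O)c(C(=O)/C=C/c3ccc(OC)c(OC)c3)c2O1 | intermediate
18 | (R)-8-[(E)-3-(3,4-dihydroxyphenyl)acryloyl]-5,7-dihydroxy-4-phenylchroman-2-one | O=C1C[C@H](c2ccccc2)c2c(O)cc(O)c(C(=O)/C=C/c3ccc(O)c(O)c3)c2O1 | target

Total step count: 11. Longest linear sequence: 11 steps (1 to 18); 11 and 15 are bought and enter directly.

**Steps most likely to fail**

Step 10. Three processes threaten the step.
- The C8 carbanion may pick up a proton before the conjugated, less electrophilic cinnamoyl carbonyl is transferred.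
- The C7 phenoxide may close irreversibly in practice onto the enone at 125 °C.
- The enone may suffer in hot fluoride.

The fallback sets out from 14. The same aryne 16 is intercepted with acetic acid (CsF, THF, 125 °C), whose small and more electrophilic acyl group should shift faster and carries no Michael acceptor. This should give (R)-8-acetyl-7-hydroxy-5-methoxy-4-phenylchroman-2-one F1. The enone is then built outside the fluoride medium by a BF3·OEt2-promoted Claisen–Schmidt condensation with 3,4-dimethoxybenzaldehyde in dioxane at rt, conditions that spare base-sensitive esters. The route is rejoined at 17.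

Step 7. Insertion of the electron-rich C3=C4 bond, which is crowded by the peri C5 methoxy group, into the phenyl–rhodium bond may be slow. Protodeboronation of 11 could then outrun addition, or facial selectivity could erode. The fallback sets out from 10. Phenylmagnesium bromide with CuBr·SMe2 in THF at −30 °C, a far more reactive phenyl donor, should add to C4 without facial control to give racemic 8-(benzyloxy)-5-methoxy-4-phenyl-7-(trimethylsilyl)chroman-2-one F2. Preparative chromatography on a chiral stationary phase then separates the R lactone from (S)-8-(benzyloxy)-5-methoxy-4-phenyl-7-(trimethylsilyl)chroman-2-one F3, which is set aside. The route is rejoined at 12, with the stereochemistry coming from resolution instead of catalysis.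

Step 11. Addition of HBr to the enone, acid-induced closure of the C7 hydroxyl onto it, and incomplete cleavage of the hindered C5 ether may compete with clean triple demethylation. The fallback sets out from 14 and moves the ether cleavage ahead of enone formation.
- The aryne is taken up by acetic acid as above to give the acetyl ketone F1.
- BBr3 in CH2Cl2 cleaves its single methyl ether on a substrate that has no enone, giving (R)-8-acetyl-5,7-dihydroxy-4-phenylchroman-2-one F4.
- An acid-promoted Claisen–Schmidt condensation with 3,4-dihydroxybenzaldehyde (dry HCl in dioxane, the classical access to unprotected polyhydroxychalcones) forms the E-enone last and arrives at 18.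

**Further compounds**
F1 | step 10 | (R)-8-acetyl-7-hydroxy-5-methoxy-4-phenylchroman-2-one | O=C1C[C@H](c2ccccc2)c2c(OC)cc(O)c(C(C)=O)c2O1
F2 | step 7 | racemic 8-(benzyloxy)-5-methoxy-4-phenyl-7-(trimethylsilyl)chroman-2-one | O=C1CC(c2ccccc2)c2c(OC)cc([Si](C)(C)C)c(OCc3ccccc3)c2O1
F3 | step 7 | (S)-8-(benzyloxy)-5-methoxy-4-phenyl-7-(trimethylsilyl)chroman-2-one | O=C1C[C@@H](c2ccccc2)c2c(OC)cc([Si](C)(C)C)c(OCc3ccccc3)c2O1
F4 | step 11 | (R)-8-acetyl-5,7-dihydroxy-4-phenylchroman-2-one | O=C1C[C@H](c2ccccc2)c2c(O)cc(O)c(C(C)=O)c2O1
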